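**Retrosynthetic overview**

Target in labdane numbering (C1–C10 decalin, C11–C16 side chain, C17 on C8, C18/C19 on C4, C20 on C10): (4S,5R,8R,9S,10R)-17-hydroxylabd-13-en-16,15-olid-19-oic acid. Late disconnections: C12–C13 (B-alkyl Suzuki coupling with 3-bromofuran-2(5H)-one), C9–H together with the C11=C12 vinyl group (allylic formate reduction), C8–C17 and C11–C12 (two carbonyl-ene reactions with formaldehyde), C9=C11 (Wittig) from a C9 ketone.
Decalin: one gold-catalysed, alkyne-initiated cation–olefin bicyclisation of an open-chain 1,5-enyne; ring B closes first through the C5–C6 bond, ring A second through the C10–C1 bond (vinylsilane terminator); the butenolide ring is attached last as a preformed unit.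
Enabling feature: the trans C5(H)–C10(CH3) ring fusion between the quaternary C4 and C9 is the imprint of an E-trisubstituted C5=C10 olefin; its CH terminus C5 attacks the gold-activated alkyne carbon C6, the tertiary C10 cation then closes ring A, and the CO2Me/CH3 pair on the preformed C4 centre selects the face.
Open-chain precursor from dimethyl (S)-malate: C4 by double Fráter–Seebach alkylation, malate C2 degraded to the C5 aldehyde, C5=C10 by Wittig olefination, C6–C8 by propargylation, which leaves a temporary C9 silyl ether that is later oxidised to the C9 ketone.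

Key step: step 9

Remark: compounds 2, 8, 10 and 24 are taken as commercial; in step 7 the (R)-configured phosphoric acid is assumed to deliver the 5R carbinol, and its antipode would be used if the sense proved opposite.

**Route**

Step 1
Reactants: 1 dimethyl (S)-malate; 2 3-bromo-1-(trimethylsilyl)prop-1-yne
Product: 3 dimethyl (2S,3R)-2-hydroxy-3-[3-(trimethylsilyl)prop-2-yn-1-yl]butanedioate
Conditions: LiN(iPr)2 (LDA, 2.2 equiv), THF, −78 to −20 °C; then 2, −78 °C to rt
Reagents that add atoms: none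
Why: Fráter–Seebach alkylation: the chelated lithium alkoxide–ester enolate dianion should be alkylated at C3 on the face anti to the C1 ester group, which sets the 2,3-anti (3R) centre.

Step 2
Reactants: 3 dimethyl (2S,3R)-2-hydroxy-3-[3-(trimethylsilyl)prop-2-yn-1-yl]butanedioate
Product: 4 dimethyl (2S,3S)-2-hydroxy-3-methyl-3-[3-(trimethylsilyl)prop-2-yn-1-yl]butanedioate
Conditions: LiN(iPr)2 (2.2 equiv), THF, −78 to −20 °C; then MeI, −78 to 0 °C
Reagents that add atoms: iodomethane, CI
Why: Second Fráter–Seebach alkylation: methyl iodide should enter on the same face of the re-formed chelated dianion, so the order propargyl-then-methyl fixes the quaternary (3S) centre that becomes C4 (new methyl = C18, retained ester = C19).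

Step 3
Reactants: 4 dimethyl (2S,3S)-2-hydroxy-3-methyl-3-[3-(trimethylsilyl)prop-2-yn-1-yl]butanedioate
Product: 5 dimethyl (2S,3S)-2-hydroxy-3-methyl-3-[(2Z)-3-(trimethylsilyl)prop-2-en-1-yl]butanedioate
Conditions: H2 (1 atm), Pd/CaCO3 poisoned with Pb(OAc)2 (Lindlar catalyst), quinoline, EtOAc, rt
Reagents that add atoms: none
Why: Syn semi-hydrogenation of the silylalkyne should give the Z-vinylsilane, the geometry needed for an endocyclic vinylsilane termination in step 9.

Step 4
Reactants: 5 dimethyl (2S,3S)-2-hydroxy-3-methyl-3-[(2Z)-3-(trimethylsilyl)prop-2-en-1-yl]butanedioate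
Product: 6 (2S,3S)-2-hydroxy-4-methoxy-3-methyl-4-oxo-3-[(2Z)-3-(trimethylsilyl)prop-2-en-1-yl]butanoic acid
Conditions: LiOH·H2O (1.05 equiv), THF/H2O, 0 °C; then 1 M HCl
Reagents that add atoms: lithium hydroxide, [Li+].[OH-]
Why: Chemoselective saponification: the unhindered, inductively activated α-hydroxy ester should hydrolyse well before the neopentyl ester on the quaternary carbon.

Step 5
Reactants: 6 (2S,3S)-2-hydroxy-4-methoxy-3-methyl-4-oxo-3-[(2Z)-3-(trimethylsilyl)prop-2-en-1-yl]butanoic acid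
Product: 7 methyl (2S,4Z)-2-formyl-2-methyl-5-(trimethylsilyl)pent-4-enoate
Conditions: Pb(OAc)4 (1.1 equiv), CH2Cl2, 0 °C to rt
Reagents that add atoms: none
Why: Oxidative decarboxylation of an α-hydroxy acid by tetravalent lead (glycol-cleavage type) should turn malate C2 into the C5 aldehyde; the adjacent quaternary centre cannot epimerise.

Step 6
Reactants: 7 methyl (2S,4Z)-2-formyl-2-methyl-5-(trimethylsilyl)pent-4-enoate; 8 2-(triphenylphosphoranylidene)propanal
Product: 9 methyl (2S,3E)-2,4-dimethyl-5-oxo-2-[(2Z)-3-(trimethylsilyl)prop-2-en-1-yl]pent-3-enoate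
Conditions: toluene, 100 °C
Reagents that add atoms: none
Why: Wittig olefination with a stabilised ylide should give the E-trisubstituted C5=C10 olefin (bulky quaternary C4 trans to the formyl group) and brings in C10, C20 and C9.

Step 7
Reactants: 9 methyl (2S,3E)-2,4-dimethyl-5-oxo-2-[(2Z)-3-(trimethylsilyl)prop-2-en-1-yl]pent-3-enoate; 10 allenylboronic acid pinacol ester
Product: 12 methyl (2S,3E,5R)-5-hydroxy-2,4-dimethyl-2-[(2Z)-3-(trimethylsilyl)prop-2-en-1-yl]oct-3-en-7-ynoate, via O-pinacolboryl ether 11 (not isolated)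
Conditions: (R)-3,3'-bis(2,4,6-triisopropylphenyl)-1,1'-binaphthyl-2,2'-diyl hydrogen phosphate (5 mol%), 4 Å MS, toluene, −20 °C; aq. NaHCO3 work-up
Reagents that add atoms: none
Why: Brønsted-acid-catalysed propargylation (SE2' allenylboration through a closed chair transition state) should add C8–C7≡C6 to the aldehyde only and set the 5R carbinol (C9, a temporary stereocentre) under catalyst control.

Step 8
Reactants: 12 methyl (2S,3E,5R)-5-hydroxy-2,4-dimethyl-2-[(2Z)-3-(trimethylsilyl)prop-2-en-1-yl]oct-3-en-7-ynoate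
Product: 13 methyl (2S,3E,5R)-5-[(tert-butyldimethylsilyl)oxy]-2,4-dimethyl-2-[(2Z)-3-(trimethylsilyl)prop-2-en-1-yl]oct-3-en-7-ynoate
Conditions: TBSOTf, 2,6-lutidine, CH2Cl2, −78 to 0 °C
Reagents that add atoms: tert-butyldimethylsilyl triflate, CC(C)(C)[Si](C)(C)OS(=O)(=O)C(F)(F)F
Why: Silylation masks the homopropargylic alcohol, which would otherwise add to the gold-activated alkyne.

Step 9
Reactants: 13 methyl (2S,3E,5R)-5-[(tert-butyldimethylsilyl)oxy]-2,4-dimethyl-2-[(2Z)-3-(trimethylsilyl)prop-2-en-1-yl]oct-3-en-7-ynoate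
Product: 14 methyl (1S,4aS,5R,8aR)-5-[(tert-butyldimethylsilyl)oxy]-1,4a-dimethyl-1,2,4a,5,6,8a-hexahydronaphthalene-1-carboxylate
Conditions: [(tBu)2(2-biphenylyl)P]Au(NCMe)SbF6 (5 mol%), (CF3)2CHOH (2 equiv), CH2Cl2, −20 °C to rt
Reagents that add atoms: none
Why: Proposed new method: the cationic monovalent-gold phosphine complex π-activates the terminal alkyne, C5 of the E-trisubstituted C5=C10 olefin attacks C6 in 6-endo-dig fashion (ring B, bond C5–C6), and the developing tertiary C10 cation is captured at C1 by the Z-vinylsilane (6-endo ipso attack, β-silyl cation, loss of the silyl group to hexafluoroisopropanol, which also protodeaurates C7) to close ring A with a C1=C2 double bond; the closest known reactions are gold-catalysed 6-endo-dig polycyclisations of 1,5-enynes with carbon and heteroatom terminators and Lewis-acid cation–olefin cyclisations terminated by Z-vinylsilanes. Both rings close through a chair–chair array in which C6 and C1 add anti across the E-olefin, so the C5–H/C10–CH3 fusion should be trans. The absolute sense at C5 and C10 is relayed from C4: the CO2Me group, not the C18 methyl, takes the position that eclipses the olefin and becomes axial, syn to C20, which avoids a methyl–methyl allylic and 1,3-diaxial contact. The 5R silyl ether (C9) is matched, since it sits "inside", becomes pseudo-axial and anti to C20, and keeps the C9–H bond out of alignment with the C10 cation, which should suppress a 1,2-hydride shift. The step needs 6-endo over 5-endo attack, secured by the C10 methyl group that makes the in-ring cation tertiary, and ring closure over elimination at C10, favoured by the fully substituted C4 (Thorpe–Ingold effect) and the β-silicon effect.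

Step 10
Reactants: 14 methyl (1S,4aS,5R,8aR)-5-[(tert-butyldimethylsilyl)oxy]-1,4a-dimethyl-1,2,4a,5,6,8a-hexahydronaphthalene-1-carboxylate
Product: 15 methyl (1S,4aS,5R,8aR)-5-[(tert-butyldimethylsilyl)oxy]-1,4a-dimethyldecahydronaphthalene-1-carboxylate
Conditions: H2 (1 atm), 10% Pd on carbon, EtOAc, rt
Reagents that add atoms: none
Why: Heterogeneous hydrogenation should saturate the two cis-disubstituted ring olefins (C1=C2, C6=C7) without forming a stereocentre or touching the silyl ether and ester.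

Step 11
Reactants: 15 methyl (1S,4aS,5R,8aR)-5-[(tert-butyldimethylsilyl)oxy]-1,4a-dimethyldecahydronaphthalene-1-carboxylate
Product: 16 methyl (1S,4aS,5R,8aR)-5-hydroxy-1,4a-dimethyldecahydronaphthalene-1-carboxylate
Conditions: HF·pyridine, THF, 0 to 40 °C
Reagents that add atoms: none
Why: Fluoride-mediated desilylation should free the hindered axial C9 alcohol and leave the ester intact.

Step 12
Reactants: 16 methyl (1S,4aS,5R,8aR)-5-hydroxy-1,4a-dimethyldecahydronaphthalene-1-carboxylate
Product: 17 methyl (1S,4aS,8aR)-1,4a-dimethyl-5-oxodecahydronaphthalene-1-carboxylate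
Conditions: Dess–Martin periodinane, NaHCO3, CH2Cl2, rt
Reagents that add atoms: none
Why: Dess–Martin oxidation gives the C9 ketone and erases the temporary C9 stereocentre; C5 and C10 are not enolisable.

Step 13
Reactants: 17 methyl (1S,4aS,8aR)-1,4a-dimethyl-5-oxodecahydronaphthalene-1-carboxylate
Product: 18 methyl (1S,4aS,8aR)-1,4a-dimethyl-5-methylidenedecahydronaphthalene-1-carboxylate
Conditions: Ph3PCH3Br, KOtBu, toluene, 90 °C
Reagents that add atoms: methylenetriphenylphosphorane (from Ph3PCH3Br and KOtBu), C=P(c1ccccc1)(c1ccccc1)c1ccccc1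
Why: Wittig methylenation with the unstabilised ylide in hot toluene should convert the hindered C9 ketone into the exocyclic C9=C11 olefin, which puts C11 in place.

Step 14
Reactants: 18 methyl (1S,4aS,8aR)-1,4a-dimethyl-5-methylidenedecahydronaphthalene-1-carboxylate
Product: 19 methyl (1S,4aS,8aR)-5-(2-hydroxyethyl)-1,4a-dimethyl-1,2,3,4,4a,7,8,8a-octahydronaphthalene-1-carboxylate
Conditions: Me2AlCl (2 equiv), (CH2O)n, CH2Cl2, 0 °C to rt
Reagents that add atoms: formaldehyde (as paraformaldehyde), C=O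
Why: Lewis-acid-promoted carbonyl-ene reaction: formaldehyde bonds to C11 (giving C12) and takes its hydrogen from C8, the only allylic position that carries one, which moves the olefin to C8=C9.

Step 15
Reactants: 19 methyl (1S,4aS,8aR)-5-(2-hydroxyethyl)-1,4a-dimethyl-1,2,3,4,4a,7,8,8a-octahydronaphthalene-1-carboxylate
Product: 20 methyl (1S,4aS,5E,6R,8aR)-5-(2-hydroxyethylidene)-6-(hydroxymethyl)-1,4a-dimethyldecahydronaphthalene-1-carboxylate
Conditions: Me2AlCl (3 equiv), (CH2O)n, CH2Cl2, −20 °C to rt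
Reagents that add atoms: formaldehyde (as paraformaldehyde), C=O
Why: Second carbonyl-ene reaction: formaldehyde should attack the less substituted C8 from the α-face, anti to the axial C20 methyl, and take its hydrogen from C11, which sets C8 (CH2OH α, equatorial) and returns the olefin to C9=C11 as an allylic alcohol.

Step 16
Reactants: 20 methyl (1S,4aS,5E,6R,8aR)-5-(2-hydroxyethylidene)-6-(hydroxymethyl)-1,4a-dimethyldecahydronaphthalene-1-carboxylate
Product: 21 methyl (1S,4aS,5E,6R,8aR)-5-{2-[(methoxycarbonyl)oxy]ethylidene}-6-{[(methoxycarbonyl)oxy]methyl}-1,4a-dimethyldecahydronaphthalene-1-carboxylate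
Conditions: ClCO2Me (2.5 equiv), pyridine, DMAP (cat.), CH2Cl2, 0 °C
Reagents that add atoms: methyl chloroformate, COC(=O)Cl
Why: Acylation of both primary alcohols: the allylic carbonate is the leaving group for step 17 and the C17 carbonate keeps that hydroxyl from attacking the π-allyl complex.

Step 17
Reactants: 21 methyl (1S,4aS,5E,6R,8aR)-5-{2-[(methoxycarbonyl)oxy]ethylidene}-6-{[(methoxycarbonyl)oxy]methyl}-1,4a-dimethyldecahydronaphthalene-1-carboxylate
Product: 22 methyl (1S,4aR,5S,6R,8aR)-5-ethenyl-6-{[(methoxycarbonyl)oxy]methyl}-1,4a-dimethyldecahydronaphthalene-1-carboxylate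
Conditions: Pd2(dba)3·CHCl3 (2.5 mol%), PBu3 (10 mol%), HCO2H, Et3N, THF, 40 °C
Reagents that add atoms: none
Why: Tsuji reduction (formate hydrogenolysis of an allylic carbonate by zerovalent palladium): with PBu3 the hydride should go to the more substituted terminus C9 of the π-allyl complex from the palladium-bearing α-face, anti to C20, which sets 9α-H (side chain β, equatorial) and leaves the terminal C11=C12 vinyl group.

Step 18
Reactants: 22 methyl (1S,4aR,5S,6R,8aR)-5-ethenyl-6-{[(methoxycarbonyl)oxy]methyl}-1,4a-dimethyldecahydronaphthalene-1-carboxylate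
Product: 23 (1S,4aR,5S,6R,8aR)-5-ethenyl-6-(hydroxymethyl)-1,4a-dimethyldecahydronaphthalene-1-carboxylic acid
Conditions: NaSEt (5 equiv), DMF, 100 °C; then 1 M HCl
Reagents that add atoms: none
Why: SN2 demethylation by thiolate at the O-methyl carbons should cleave the hindered axial C19 methyl ester, which resists acyl substitution, and the methyl carbonate, whose monoanion loses CO2.

Step 19
Reactants: 23 (1S,4aR,5S,6R,8aR)-5-ethenyl-6-(hydroxymethyl)-1,4a-dimethyldecahydronaphthalene-1-carboxylic acid; 24 3-bromofuran-2(5H)-one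
Product: 26 (1S,4aR,5S,6R,8aR)-6-(hydroxymethyl)-1,4a-dimethyl-5-[2-(2-oxo-2,5-dihydrofuran-3-yl)ethyl]decahydronaphthalene-1-carboxylic acid (target), via B-alkyl-9-borabicyclononane 25 (not isolated)
Conditions: 9-BBN (3.5 equiv), THF, 0 °C to rt; then 24, PdCl2(dppf) (5 mol%), AsPh3 (10 mol%), Cs2CO3, DMF/H2O, rt; dilute HCl work-up
Reagents that add atoms: none
Why: B-alkyl Suzuki–Miyaura coupling: anti-Markovnikov hydroboration of the terminal vinyl group and coupling with the α-bromobutenolide should form C12–C13 and install the α-substituted butenolide without touching a stereocentre.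

**Compound list**

1 | dimethyl (S)-malate | COC(=O)C[C@H](O)C(=O)OC | starting material
2 | 3-bromo-1-(trimethylsilyl)prop-1-yne | C[Si](C)(C)C#CCBr | starting material
3 | dimethyl (2S,3R)-2-hydroxy-3-[3-(trimethylsilyl)prop-2-yn-1-yl]butanedioate | COC(=O)[C@@H](O)[C@@H](CC#C[Si](C)(C)C)C(=O)OC | intermediate
4 | dimethyl (2S,3S)-2-hydroxy-3-methyl-3-[3-(trimethylsilyl)prop-2-yn-1-yl]butanedioate | COC(=O)[C@@H](O)[C@](C)(CC#C[Si](C)(C)C)C(=O)OC | intermediate
5 | dimethyl (2S,3S)-2-hydroxy-3-methyl-3-[(2Z)-3-(trimethylsilyl)prop-2-en-1-yl]butanedioate | COC(=O)[C@@H](O)[C@](C)(C/C=C\[Si](C)(C)C)C(=O)OC | intermediate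
6 | (2S,3S)-2-hydroxy-4-methoxy-3-methyl-4-oxo-3-[(2Z)-3-(trimethylsilyl)prop-2-en-1-yl]butanoic acid | OC(=O)[C@@H](O)[C@](C)(C/C=C\[Si](C)(C)C)C(=O)OC | intermediate
7 | methyl (2S,4Z)-2-formyl-2-methyl-5-(trimethylsilyl)pent-4-enoate | C[Si](C)(C)/C=C\C[C@](C)(C(=O)OC)C=O | intermediate
8 | 2-(triphenylphosphoranylidene)propanal | CC(C=O)=P(c1ccccc1)(c1ccccc1)c1ccccc1 | starting material
9 | methyl (2S,3E)-2,4-dimethyl-5-oxo-2-[(2Z)-3-(trimethylsilyl)prop-2-en-1-yl]pent-3-enoate | C[Si](C)(C)/C=C\C[C@](C)(C(=O)OC)/C=C(\C)C=O | intermediate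
10 | allenylboronic acid pinacol ester (4,4,5,5-tetramethyl-2-(propa-1,2-dien-1-yl)-1,3,2-dioxaborolane) | C=C=CB1OC(C)(C)C(C)(C)O1 | starting material
11 | O-pinacolboryl ether of 12: methyl (2S,3E,5R)-2,4-dimethyl-5-[(4,4,5,5-tetramethyl-1,3,2-dioxaborolan-2-yl)oxy]-2-[(2Z)-3-(trimethylsilyl)prop-2-en-1-yl]oct-3-en-7-ynoate | C[Si](C)(C)/C=C\C[C@](C)(C(=O)OC)/C=C(\C)[C@H](OB1OC(C)(C)C(C)(C)O1)CC#C | intermediate
12 | methyl (2S,3E,5R)-5-hydroxy-2,4-dimethyl-2-[(2Z)-3-(trimethylsilyl)prop-2-en-1-yl]oct-3-en-7-ynoate | C[Si](C)(C)/C=C\C[C@](C)(C(=O)OC)/C=C(\C)[C@H](O)CC#C | intermediate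
13 | methyl (2S,3E,5R)-5-[(tert-butyldimethylsilyl)oxy]-2,4-dimethyl-2-[(2Z)-3-(trimethylsilyl)prop-2-en-1-yl]oct-3-en-7-ynoate | C[Si](C)(C)/C=C\C[C@](C)(C(=O)OC)/C=C(\C)[C@H](O[Si](C)(C)C(C)(C)C)CC#C | intermediate
14 | methyl (1S,4aS,5R,8aR)-5-[(tert-butyldimethylsilyl)oxy]-1,4a-dimethyl-1,2,4a,5,6,8a-hexahydronaphthalene-1-carboxylate (trans-fused; OTBS on C9 α, CO2Me on C4 β, C20 β) | C[C@]12C=CC[C@](C)(C(=O)OC)[C@@H]1C=CC[C@H]2O[Si](C)(C)C(C)(C)C | intermediate
15 | methyl (1S,4aS,5R,8aR)-5-[(tert-butyldimethylsilyl)oxy]-1,4a-dimethyldecahydronaphthalene-1-carboxylate | C[C@]12CCC[C@](C)(C(=O)OC)[C@@H]1CCC[C@H]2O[Si](C)(C)C(C)(C)C | intermediate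
16 | methyl (1S,4aS,5R,8aR)-5-hydroxy-1,4a-dimethyldecahydronaphthalene-1-carboxylate | C[C@]12CCC[C@](C)(C(=O)OC)[C@@H]1CCC[C@H]2O | intermediate
17 | methyl (1S,4aS,8aR)-1,4a-dimethyl-5-oxodecahydronaphthalene-1-carboxylate | C[C@]12CCC[C@](C)(C(=O)OC)[C@@H]1CCCC2=O | intermediate
18 | methyl (1S,4aS,8aR)-1,4a-dimethyl-5-methylidenedecahydronaphthalene-1-carboxylate | C[C@]12CCC[C@](C)(C(=O)OC)[C@@H]1CCCC2=C | intermediate
19 | methyl (1S,4aS,8aR)-5-(2-hydroxyethyl)-1,4a-dimethyl-1,2,3,4,4a,7,8,8a-octahydronaphthalene-1-carboxylate | C[C@]12CCC[C@](C)(C(=O)OC)[C@@H]1CCC=C2CCO | intermediate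
20 | methyl (1S,4aS,5E,6R,8aR)-5-(2-hydroxyethylidene)-6-(hydroxymethyl)-1,4a-dimethyldecahydronaphthalene-1-carboxylate | C[C@]12CCC[C@](C)(C(=O)OC)[C@@H]1CC[C@@H](CO)/C2=C\CO | intermediate
21 | methyl (1S,4aS,5E,6R,8aR)-5-{2-[(methoxycarbonyl)oxy]ethylidene}-6-{[(methoxycarbonyl)oxy]methyl}-1,4a-dimethyldecahydronaphthalene-1-carboxylate | C[C@]12CCC[C@](C)(C(=O)OC)[C@@H]1CC[C@@H](COC(=O)OC)/C2=C\COC(=O)OC | intermediate
22 | methyl (1S,4aR,5S,6R,8aR)-5-ethenyl-6-{[(methoxycarbonyl)oxy]methyl}-1,4a-dimethyldecahydronaphthalene-1-carboxylate | C[C@]12CCC[C@](C)(C(=O)OC)[C@@H]1CC[C@@H](COC(=O)OC)[C@@H]2C=C | intermediate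
23 | (1S,4aR,5S,6R,8aR)-5-ethenyl-6-(hydroxymethyl)-1,4a-dimethyldecahydronaphthalene-1-carboxylic acid | C[C@]12CCC[C@](C)(C(=O)O)[C@@H]1CC[C@@H](CO)[C@@H]2C=C | intermediate
24 | 3-bromofuran-2(5H)-one | O=C1OCC=C1Br | starting material
25 | B-alkyl-9-borabicyclononane of 23: (1S,4aR,5S,6R,8aR)-5-[2-(9-borabicyclo[3.3.1]nonan-9-yl)ethyl]-6-(hydroxymethyl)-1,4a-dimethyldecahydronaphthalene-1-carboxylic acid (OH and CO2H transiently O-borylated in the flask) | C[C@]12CCC[C@](C)(C(=O)O)[C@@H]1CC[C@@H](CO)[C@@H]2CCB1C2CCCC1CCC2 | intermediate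
26 | (1S,4aR,5S,6R,8aR)-6-(hydroxymethyl)-1,4a-dimethyl-5-[2-(2-oxo-2,5-dihydrofuran-3-yl)ethyl]decahydronaphthalene-1-carboxylic acid | C[C@]12CCC[C@](C)(C(=O)O)[C@@H]1CC[C@@H](CO)[C@@H]2CCC1=CCOC1=O | target

**Step count and risks**

Total step count: 19. Longest linear sequence: 19 steps (1 to 26); 2, 8, 10 and 24 enter as purchased reagents.

Step 9 (Proposed new method). What may go wrong: loss of the C10 cation by proton elimination or by a 1,2-hydride shift from C9 before the weakly nucleophilic vinylsilane attacks, competition by the 5-endo pathway, or low facial selectivity relayed from C4.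

Step 15. What may go wrong: no reaction at the hindered trisubstituted C8=C9 olefin, attack of formaldehyde from the β-face, or ionisation and Prins-type side reactions of the allylic aluminium alkoxide that is formed. Fallback (hydroboration in place of the ene reaction), setting out from 19: N-(phenylselanyl)phthalimide and PBu3 give the phenyl selenide F1. BH3·SMe2 followed by pinacol should add boron to C8 and hydrogen to C9, both from the α-face, to give the boronic ester F2. Matteson homologation (BrCH2Cl, n-BuLi, −78 °C) inserts C17 to give the homologated boronic ester F3. H2O2/NaOH then oxidises the C–B bond to C17–OH and the selenide to the selenoxide, whose syn-elimination makes the vinyl group, to give the hydroxy ester F4. NaSEt in DMF demethylates F4 and the route is rejoined at 23.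

Step 17. What may go wrong: hydride transfer to the primary terminus C12 (ethylidene in place of vinyl), β-hydride elimination to a diene, or delivery from the β-face. Fallback (diazene-mediated reductive transposition in place of palladium catalysis), setting out from 20: NaSEt in DMF gives the dihydroxy acid F5. MnO2 oxidises only the allylic alcohol to the enal F6. TsNHNH2 gives the tosylhydrazone F7. Catecholborane, then NaOAc·3H2O with warming, reduces it to the allylic diazene, which loses N2 with hydrogen transfer to C9, expected on the less hindered α-face, and shift of the double bond to C11=C12. This comes back to the route at 23.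

**Further compounds**

F1 | step 15 | methyl (1S,4aS,8aR)-1,4a-dimethyl-5-[2-(phenylselanyl)ethyl]-1,2,3,4,4a,7,8,8a-octahydronaphthalene-1-carboxylate | C[C@]12CCC[C@](C)(C(=O)OC)[C@@H]1CCC=C2CC[Se]c1ccccc1
F2 | step 15 | methyl (1S,4aR,5S,6R,8aR)-1,4a-dimethyl-5-[2-(phenylselanyl)ethyl]-6-(4,4,5,5-tetramethyl-1,3,2-dioxaborolan-2-yl)decahydronaphthalene-1-carboxylate | C[C@]12CCC[C@](C)(C(=O)OC)[C@@H]1CC[C@@H](B3OC(C)(C)C(C)(C)O3)[C@@H]2CC[Se]c1ccccc1
F3 | step 15 | methyl (1S,4aR,5S,6R,8aR)-1,4a-dimethyl-5-[2-(phenylselanyl)ethyl]-6-[(4,4,5,5-tetramethyl-1,3,2-dioxaborolan-2-yl)methyl]decahydronaphthalene-1-carboxylate | C[C@]12CCC[C@](C)(C(=O)OC)[C@@H]1CC[C@@H](CB3OC(C)(C)C(C)(C)O3)[C@@H]2CC[Se]c1ccccc1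
F4 | step 15 | methyl (1S,4aR,5S,6R,8aR)-5-ethenyl-6-(hydroxymethyl)-1,4a-dimethyldecahydronaphthalene-1-carboxylate | C[C@]12CCC[C@](C)(C(=O)OC)[C@@H]1CC[C@@H](CO)[C@@H]2C=C
F5 | step 17 | (1S,4aS,5E,6R,8aR)-5-(2-hydroxyethylidene)-6-(hydroxymethyl)-1,4a-dimethyldecahydronaphthalene-1-carboxylic acid | C[C@]12CCC[C@](C)(C(=O)O)[C@@H]1CC[C@@H](CO)/C2=C\CO
F6 | step 17 | (1S,4aS,5E,6R,8aR)-6-(hydroxymethyl)-1,4a-dimethyl-5-(2-oxoethylidene)decahydronaphthalene-1-carboxylic acid | C[C@]12CCC[C@](C)(C(=O)O)[C@@H]1CC[C@@H](CO)/C2=C\C=O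
F7 | step 17 | 4-methylbenzenesulfonylhydrazone of F6 (C=N geometry not defined) | C[C@]12CCC[C@](C)(C(=O)O)[C@@H]1CC[C@@H](CO)/C2=C\C=NNS(=O)(=O)c1ccc(C)cc1
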